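**Assumptions**
- The target is a vescalagin/castalagin-type C-glucosidic ellagitannin. The SMILES fixes C1 as R, with the C1–OH cis to the C2–C3 bond across the new lactone ring.
- The SMILES does not encode the three biaryl axes. I assume the natural senses, each set by its tether to the D-glucose centres.
- Intermediates with a free anomeric centre are anomeric mixtures and are drawn without anomeric stereochemistry.
- Bn = CH2Ph.

**Retrosynthesis**
- The target is the global debenzylation product of its pentadecabenzyl ether.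
- That ether comes from a photochemical dehydrogenative biaryl coupling between the O5-aroyl ring and the single free C–H of the neighbouring O3-aroyl ring. This closes the last macrocycle and completes the nonahydroxyterphenoyl unit.
- The precursor of that coupling is made by an intramolecular Friedel–Crafts hydroxyalkylation of the C1 aldehyde by the O2-aroyl ring. This forms the six-membered lactone and sets C1.
- The aldehyde is unmasked from an open-chain 5-O-aroyl dithioacetal, which comes from the 2,3;4,6-bis-HHDP glucopyranose. That in turn comes from a double Ullmann coupling on 2,3,4,6-tetra-O-(2-iodoaroyl)-D-glucopyranose, made from D-glucose and an iodogallic acid.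
- Ring order: the two HHDP rings (4,6 and 2,3) first, then the C1 lactone, then the A–B macrocycle.

---

**Step 1**
Reactants: 1 (3,4,5-tris(benzyloxy)benzoic acid)
Product: 2 (2-iodo-3,4,5-tris(benzyloxy)benzoic acid)
Conditions: NIS (1.05 equiv), cat. TFA, MeCN, 0 °C → rt, dark
Reagents that add atoms: N-iodosuccinimide, O=C1CCC(=O)N1I (adds I)
Why: Electrophilic aromatic iodination goes at C2, which is ortho to the 3-OBn and para to the 5-OBn; the two ortho positions are equivalent, so 1.05 equiv gives mono-iodination.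

**Step 2**
Reactants: 3 (D-glucose, 1 equiv) and 2 (2-iodo-3,4,5-tris(benzyloxy)benzoic acid, 5.5 equiv; five aroyl groups are transferred)
Product: 4 (penta-O-(2-iodo-3,4,5-tribenzyloxybenzoyl)-D-glucopyranose)
Conditions: EDC·HCl (6 equiv), DMAP (1 equiv), DMF/CH2Cl2 1:1, rt, 48 h
Reagents that add atoms: 2-iodo-3,4,5-tris(benzyloxy)benzoic acid (compound 2), OC(=O)c1cc(OCc2ccccc2)c(OCc2ccccc2)c(OCc2ccccc2)c1I (adds five 2-iodoaroyl groups; overall 3 + 5 × 2 → 4 + 5 H2O)
Why: Steglich esterification acylates all five hydroxyls of glucose with five equivalents of the acid, and it does not touch C2–C5, so the D-gluco configuration is kept.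

**Step 3**
Reactants: 4
Product: 5 (2,3,4,6-tetra-O-(2-iodoaroyl)-D-glucopyranose, 1-OH free)
Conditions: H2NNH2·HOAc (1.5 equiv), DMF, rt
Reagents that add atoms: none (the hydrazine ends up only in the cleaved aroyl hydrazide)
Why: The anomeric aroyl ester is the most electrophilic and the least hindered, so hydrazinolysis removes it selectively, as in selective anomeric deacylation of per-acylated sugars.

**Step 4**
Reactants: 5
Product: 6 (2,3;4,6-bis-HHDP-D-glucopyranose hemiacetal, dodecabenzyl ether)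
Conditions: activated Cu powder (20 equiv), DMF, 130 °C
Reagents that add atoms: none (Cu removes the four iodine atoms as CuI)
Why: Intramolecular Ullmann coupling; in the ⁴C₁ pyranose the 2,3- and 4,6-diaroyl pairs are the geometrically accessible ones (the arrangement of casuarictin-type ellagitannins), and the ester tethers to the sugar allow only the natural atropisomer of each HHDP ring.

**Step 5**
Reactants: 6
Product: 7 (open-chain 5-OH diethyl dithioacetal of the bis-HHDP glucose)
Conditions: EtSH (30 equiv), conc. HCl, CH2Cl2, 0 °C → rt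
Reagents that add atoms: ethanethiol, CCS (adds two SEt; 6 + 2 EtSH → 7 + H2O)
Why: Fischer mercaptolysis of the hemiacetal opens the pyranose to the acyclic dithioacetal, frees O5 and fixes C1 as an aldehyde equivalent; C2–C5 are untouched.

**Step 6**
Reactants: 7, 1 (3,4,5-tris(benzyloxy)benzoic acid)
Product: 8 (5-O-(3,4,5-tribenzyloxybenzoyl) dithioacetal)
Conditions: EDC·HCl, DMAP, CH2Cl2, rt
Reagents that add atoms: none
Why: Steglich esterification of the only free hydroxyl installs ring A on O5.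

**Step 7**
Reactants: 8
Product: 9 (aldehydo-sugar: 5-O-aroyl-2,3;4,6-bis-HHDP-aldehydo-D-glucose)
Conditions: MeI (20 equiv), CaCO3, MeCN/H2O 9:1, 50 °C
Reagents that add atoms: water, O (supplies the aldehyde oxygen; MeI leaves as MeSEt)
Why: S-methylation then hydrolysis of the dithioacetal under essentially neutral, buffered conditions avoids epimerising the α-acyloxy aldehyde.

**Step 8**
Reactants: 9
Product: 10 (C1-hydroxy compound with the six-membered C1–ring E lactone)
Conditions: Sc(OTf)3 (20 mol%), ClCH2CH2Cl, 0 → 40 °C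
Reagents that add atoms: none (isomerisation)
Why: Intramolecular Friedel–Crafts hydroxyalkylation: the only free ortho C–H of the O2-aroyl ring (ortho to a 5-OBn and para to a 3-OBn) attacks the Sc-activated C1 aldehyde through a six-membered half-chair transition state. The C3 side chain sits pseudo-equatorial on the forming lactone, and A(1,3)-type strain with the neighbouring OBn orients C1–H toward it, giving the C1-OH cis to the C2–C3 bond (1R); C1 is therefore set by substrate control from C2.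

**Step 9**
Reactants: 10
Product: 11 (pentadecabenzyl ether of the target)
Conditions: [Mes-Acr-Me]⁺BF4⁻ (5 mol%), Co(dmgH)2pyCl (10 mol%), HFIP/CH2Cl2 1:4, blue LEDs (450 nm), N2, rt, 24 h
Reagents that add atoms: none (H2 is released)
Why: Proposed new method: the excited acridinium oxidises the most electron-rich arene, the ring B biaryl, to its radical cation, and the tethered ring A attacks the single free ortho C–H of ring B. Loss of H⁺ and cobaloxime-mediated H2 release rearomatise the ring to the tetra-ortho-substituted biaryl, with no halogen, free phenol or stoichiometric oxidant needed. The closest known reactions are Kita-type PIFA/BF3 intramolecular biaryl coupling and photoredox/cobaloxime dehydrogenative arene–arene coupling, here extended to a polybenzyloxy aroyl ester macrocyclisation. The 11-membered tether to C3 and C5 favours the natural atropisomer, and C1–OH and all stereocentres are untouched.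

**Step 10**
Reactants: 11
Product: 12 (target)
Conditions: H2 (1 atm), Pd(OH)2/C, THF/MeOH 1:1, rt
Reagents that add atoms: none (only H is added)
Why: Hydrogenolysis removes all 15 O-benzyl groups; the aryl lactones, the biaryl axes and the stereocentres survive, and the benzylic C1-OH is retained under these mild conditions.

---

**Compound list**

1 | 3,4,5-tris(benzyloxy)benzoic acid | OC(=O)c1cc(OCc9ccccc9)c(OCc9ccccc9)c(OCc9ccccc9)c1 | starting material
2 | 2-iodo-3,4,5-tris(benzyloxy)benzoic acid | OC(=O)c1cc(OCc9ccccc9)c(OCc9ccccc9)c(OCc9ccccc9)c1I | intermediate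
3 | D-glucose (pyranose form, anomeric centre undefined) | OC[C@H]1OC(O)[C@H](O)[C@@H](O)[C@@H]1O | starting material
4 | penta-O-(2-iodo-3,4,5-tribenzyloxybenzoyl)-D-glucopyranose | O=C(c2cc(OCc9ccccc9)c(OCc9ccccc9)c(OCc9ccccc9)c2I)OC1O[C@H](COC(=O)c2cc(OCc9ccccc9)c(OCc9ccccc9)c(OCc9ccccc9)c2I)[C@@H](OC(=O)c2cc(OCc9ccccc9)c(OCc9ccccc9)c(OCc9ccccc9)c2I)[C@H](OC(=O)c2cc(OCc9ccccc9)c(OCc9ccccc9)c(OCc9ccccc9)c2I)[C@H]1OC(=O)c2cc(OCc9ccccc9)c(OCc9ccccc9)c(OCc9ccccc9)c2I | intermediate
5 | 2,3,4,6-tetra-O-(2-iodo-3,4,5-tribenzyloxybenzoyl)-D-glucopyranose | OC1O[C@H](COC(=O)c2cc(OCc9ccccc9)c(OCc9ccccc9)c(OCc9ccccc9)c2I)[C@@H](OC(=O)c2cc(OCc9ccccc9)c(OCc9ccccc9)c(OCc9ccccc9)c2I)[C@H](OC(=O)c2cc(OCc9ccccc9)c(OCc9ccccc9)c(OCc9ccccc9)c2I)[C@H]1OC(=O)c2cc(OCc9ccccc9)c(OCc9ccccc9)c(OCc9ccccc9)c2I | intermediate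
6 | 2,3;4,6-bis-(hexabenzyl-HHDP)-D-glucopyranose | O=C1OC[C@H]2OC(O)[C@@H]3OC(=O)c4cc(OCc9ccccc9)c(OCc9ccccc9)c(OCc9ccccc9)c4-c4c(OCc9ccccc9)c(OCc9ccccc9)c(OCc9ccccc9)cc4C(=O)O[C@H]3[C@@H]2OC(=O)c2cc(OCc9ccccc9)c(OCc9ccccc9)c(OCc9ccccc9)c2-c2c1cc(OCc9ccccc9)c(OCc9ccccc9)c2OCc9ccccc9 | intermediate
7 | open-chain 5-OH diethyl dithioacetal of the bis-HHDP glucose | O=C1OC[C@@H](O)[C@@H](OC(=O)c2cc(OCc9ccccc9)c(OCc9ccccc9)c(OCc9ccccc9)c2-c2c1cc(OCc9ccccc9)c(OCc9ccccc9)c2OCc9ccccc9)[C@@H]3OC(=O)c4cc(OCc9ccccc9)c(OCc9ccccc9)c(OCc9ccccc9)c4-c4c(OCc9ccccc9)c(OCc9ccccc9)c(OCc9ccccc9)cc4C(=O)O[C@H]3C(SCC)SCC | intermediate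
8 | 5-O-(3,4,5-tribenzyloxybenzoyl) derivative of 7 | O=C1OC[C@@H](OC(=O)c5cc(OCc9ccccc9)c(OCc9ccccc9)c(OCc9ccccc9)c5)[C@@H](OC(=O)c2cc(OCc9ccccc9)c(OCc9ccccc9)c(OCc9ccccc9)c2-c2c1cc(OCc9ccccc9)c(OCc9ccccc9)c2OCc9ccccc9)[C@@H]3OC(=O)c4cc(OCc9ccccc9)c(OCc9ccccc9)c(OCc9ccccc9)c4-c4c(OCc9ccccc9)c(OCc9ccccc9)c(OCc9ccccc9)cc4C(=O)O[C@H]3C(SCC)SCC | intermediate
9 | aldehydo-sugar from 8 | O=C1OC[C@@H](OC(=O)c5cc(OCc9ccccc9)c(OCc9ccccc9)c(OCc9ccccc9)c5)[C@@H](OC(=O)c2cc(OCc9ccccc9)c(OCc9ccccc9)c(OCc9ccccc9)c2-c2c1cc(OCc9ccccc9)c(OCc9ccccc9)c2OCc9ccccc9)[C@@H]3OC(=O)c4cc(OCc9ccccc9)c(OCc9ccccc9)c(OCc9ccccc9)c4-c4c(OCc9ccccc9)c(OCc9ccccc9)c(OCc9ccccc9)cc4C(=O)O[C@H]3C=O | intermediate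
10 | C1-aryl, 1-hydroxy lactone from 9 | O=C1OC[C@@H](OC(=O)c5cc(OCc9ccccc9)c(OCc9ccccc9)c(OCc9ccccc9)c5)[C@@H](OC(=O)c2cc(OCc9ccccc9)c(OCc9ccccc9)c(OCc9ccccc9)c2-c2c1cc(OCc9ccccc9)c(OCc9ccccc9)c2OCc9ccccc9)[C@@H]3OC(=O)c4cc(OCc9ccccc9)c(OCc9ccccc9)c(OCc9ccccc9)c4-c4c(OCc9ccccc9)c(OCc9ccccc9)c(OCc9ccccc9)c6c4C(=O)O[C@H]3[C@@H]6O | intermediate
11 | pentadecabenzyl ether of the target | O=C1OC[C@H]2OC(=O)c3cc(OCc9ccccc9)c(OCc9ccccc9)c(OCc9ccccc9)c3-c3c(OCc9ccccc9)c(OCc9ccccc9)c(OCc9ccccc9)c4c3C(=O)O[C@H]([C@H]3OC(=O)c5c-4c(OCc9ccccc9)c(OCc9ccccc9)c(OCc9ccccc9)c5[C@H]3O)[C@@H]2OC(=O)c2cc(OCc9ccccc9)c(OCc9ccccc9)c(OCc9ccccc9)c2-c2c1cc(OCc9ccccc9)c(OCc9ccccc9)c2OCc9ccccc9 | intermediate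
12 | target (CID 12302513) | O=C1OC[C@H]2OC(=O)c3cc(O)c(O)c(O)c3-c3c(O)c(O)c(O)c4c3C(=O)O[C@H]([C@H]3OC(=O)c5c-4c(O)c(O)c(O)c5[C@H]3O)[C@@H]2OC(=O)c2cc(O)c(O)c(O)c2-c2c1cc(O)c(O)c2O | target

---

**Totals:** 10 steps. The longest linear sequence is 10 steps (1 → 2 → 4 → 5 → 6 → 7 → 8 → 9 → 10 → 11 → 12); counted from D-glucose alone it is 9.

**Three steps most likely to fail**

1. **Step 9 (new photochemical A–B coupling).**
   - Risks: ring A coupling at the free C–H of ring C or D, oxidation of the benzylic C1-OH, and formation of the wrong atropisomer.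
   - Fallback (known chemistry): use 2-iodo acid 2 instead of 1 in Step 6, so O5 carries a 2-iodoaroyl group. Steps 7 and 8 are unchanged. Then close the A–B macrocycle by intramolecular Pd-catalysed direct C–H arylation of ring B (Pd(OAc)2, PCy3·HBF4, PivOH, K2CO3, DMA, 110 °C) before the final hydrogenolysis.

2. **Step 8 (Friedel–Crafts C1 closure and C1 configuration).**
   - Risks: the ester-bearing, fully benzylated ring E is weakly nucleophilic, and the 1S epimer may form.
   - Fallback: close C1 by an intramolecular Nozaki–Hiyama–Kishi aryl addition instead. Deliver the O2 aroyl group as a 6-bromo-2-iodoaroyl ester, using regioselective acylation of the 2-OH of a 4,6-O-benzylidene glucose. Run the Ullmann selectively at C–I, unmask the aldehyde, and cyclise the aryl bromide onto it with CrCl2/cat. NiCl2 in DMF.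

3. **Step 5 (open-chain dithioacetal from the acylated hemiacetal).**
   - Risks: the reaction may stop at the ethyl thioglycoside, and the free 5-OH may undergo acyl migration.
   - Fallback: open the hemiacetal as an aldoxime instead (NH2OH·HCl, pyridine) to give the open-chain 5-OH oxime. Aroylate O5 with 1 under the Step 6 conditions. Then regenerate the aldehyde by deoximation (aq. TiCl3/NH4OAc) to reach compound 9 and continue with Step 8.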